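The flask is reckoned in turnovers, not in minutes. X stands in solution at 35 mM when saturated, so a charge of J counts as c_J/c_X refills of the solution, on the assumption of one X for each J.

all flasks: X 35 mM (held)
- zeta: J 0.20 M; run made earlier
- theta: J 0.30 M; run made earlier
- flask: J 0.40 M; time 40 min

| run | time / min | D / % |
|---|---|---|
| zeta | 1.33 | 29.4 |
| zeta | 3.00 | 50.5 |
| zeta | 6.00 | 56.4 |
| zeta | 15.0 | 42.6 |
| zeta | 30.0 | 37.7 |
| theta | 1.33 | 27.0 |
| theta | 3.00 | 45.9 |
| theta | 6.00 | 51.6 |
| theta | 15.0 | 40.8 |
| theta | 30.0 | 33.1 |

(readings scatter by 1 percentage point)

- time up to 40 min at which D stands highest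
- the amount of D, in percent of the J charged, at that time
- earliest time at which at least nineteen twentieths of that best amount are there, in min
- latest time at which they still are, in min

Zeta counts 5.71 turnovers and theta 8.57. The zeta run reads highest at 6.00 min, with 56.4 %, and the theta run reads highest at the same time, with 51.6 %. The highest D reading drops by 1.7 percentage points per added turnover, a loss of selectivity for D, and this drop is called here the price of a turnover. The flask counts 11.4 turnovers, which is 2.86 beyond theta. So this reckoning puts its peak at 46.8 %, near 6.00 min.

The weak link is the price, since it rests on one pair of readings, each scattering by 1 point. The pair at 3.00 min is a separate measurement and gives 1.6 points, which carries the peak to 47.0 %. The price stands.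

The forecast commits to 48 % at 5.5 min, a little above this reckoning, with the window asked for running from 4 min to 8 min. Its ground is that “the percent yield falls as J rises while the time scale barely moves”.

The flask reaches 46.6 % at 5.67 min, and the window asked for runs from 3.91 min to 8.27 min.

    X ⇌ Z, rate k1*(csat - [Z]) (kL = 0.131 s⁻¹)
    J + Z → D (k = 0.198 M⁻¹ s⁻¹)
    J + D → Q (k = 0.00981 M⁻¹ s⁻¹)
    D ⇌ E (K = 1.20, k = 0.00131 s⁻¹)

Starting from the zeta run, changing the time leaves the best at 56.7 %, while changing the amount of J takes it to 46.6 %. A further flask with 0.24 M of J counts 6.86 turnovers, so the price puts its peak at 54.5 %. That flask reaches 54.4 %.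

Readings and results were generated by integration for substances that don't exist.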